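Per minute is the unit I reckon in for what each flask does to its electrophile, which meets nucleophile to give target while protic impurity stands beside them.

| flask | electrophile | nucleophile | protic impurity | remark | time |
|---|---|---|---|---|---|
| epsilon | 0.40 M | 0.57 M | 0.40 M | run made earlier |  |
| gamma | 0.40 M | 2.5 M | 0.40 M | run made earlier |  |
| ash | 0.40 M | 1.80 M | 0.400 M |  | 80 min |
| maple | 0.40 M | 0.880 M | 0.400 M |  | 80 min |
| larch | 0.40 M | 0.440 M | 0.400 M |  | 80 min |

| run | time / min | electrophile / % | target / % |
|---|---|---|---|
| epsilon | 8.00 | 91.3 | 9.4 |
| epsilon | 20.0 | 86.1 | 14.4 |
| epsilon | 40.0 | 82.7 | 18.1 |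
| epsilon | 60.0 | 80.8 | 20.4 |
| gamma | 5.00 | 59.0 | 39.8 |
| gamma | 10.0 | 37.4 | 62.4 |
| gamma | 25.0 | 10.6 | 88.5 |
| gamma | 60.0 | 1.4 | 99.1 |

(each reading ± 0.5 percentage points)



- part of the electrophile that has reacted at the end, ash
- part of the electrophile that has reacted at the end, maple
- part of the electrophile that has reacted at the end, larch
- what raising the concentration of nucleophile from its lowest to its highest value here does to the part of the electrophile that has reacted (changes below 5 percentage points count as none) (it falls / it rises / no change)

Gamma loses 0.106 /min of its electrophile up to its first reading, with nucleophile net of impurity at 5.25 electrophile charges, so I take 0.0201 /min per charge of nucleophile. In maple the impurity leaves a factor 0.545 of the nucleophile, so maple starts at 0.0241 /min.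

Epsilon shows the next slowing: it stalls near 20.4%, about half of its net nucleophile, so I read each electrophile reacted as costing two nucleophile. Epsilon's limit by this count is 21.2%, just above that reading.

For maple, nucleophile charge minus impurity charge, halved and taken as a fraction of the electrophile charge, is 60.0%: its ceiling, the part reacted that this count allows, with nucleophile the limiting reagent. Halfway there, maple's rate has fallen by a factor 0.5 through nucleophile and 0.700 through electrophile. Summing that falling rate over 80 min gives 52.1%.

Ash's ceiling, 175%, lies above the whole charge, and the same sum gives 96.0%. Larch's ceiling is 5.00%, but epsilon's first reading runs 3.7 percentage points ahead of my sum, so I add that lead and say 8.71%. The part reacted therefore rises with nucleophile.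

The forecast, holding that “the protic impurity quickly destroys nucleophile roughly 1:1”, gives 93% for ash, 47% for maple, below my figure, and 10% for larch, and on the trend says it rises.

The flasks give 96.6%, 52.9% and 8.88%: it rises, by 88 points.

    acid set free + target → side product (k = 4.39 × 10⁻⁴ /M/s)
    electrophile + nucleophile → acid set free + target (k = 8.90 × 10⁻⁴ /M/s)
    nucleophile + protic impurity → quenched reagent (k = 0.0255 /M/s)
    nucleophile + acid set free ⇌ protonated nucleophile, settled at all times (K = 8900 /M)

In maple at 80.0 min, protonated nucleophile stands at 0.211 M, level with the target, 0.212 M, so that is where the second nucleophile per electrophile is found. The neighbour is maple left until 2.5 h, with all amounts held, so its ceiling stays 60.0%. The same sum gives 57.7%. The flask gives 58.2%, below the ceiling, with 1.9% of its nucleophile still free. Maple left until 800 min has reacted 64.1%, past that ceiling, with side product at 6.94%.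

All runs are simulated for an exercise.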